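Everything rests on the C5a–C6 bond of the cyclohexane ring (benzoxepine numbering: O1, C2–C5, C5a, C6–C9, C9a). In the key step a silyl triflate opens the terminal epoxide of a bis-epoxide chain, the inner epoxide oxygen closes the oxepane as an epoxonium ion, and a Z-silyl enol ether (C6=C7) attacks the tertiary C5a with inversion. One operation thus closes the cyclohexane as the last ring, relays the trans C5a/C9a fusion from an E-epoxide, sets C6 and leaves a C7 ketone for equatorial methyl addition. The precursor is a geranyl-derived bis-epoxy silyl enol ether that already carries the complete hydroazulene.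

Key step: step 14

Remark: 2,4,4-trimethylcyclohex-2-en-1-one (1) is taken to be a catalogue compound.
Remark: the sense of induction of the ferrocenyl diphosphine in step 2 is assumed; the mirror-image ligand is used if the opposite sense is found.
Numbering in names: hydroazulene C1 (carbinol), C2, C3, C3a, C4 (CMe2), C5 (side-chain carbon), C6 (methyl-bearing alkene carbon), C7, C8, C8a. "Az" = (1R,3aR,5S,8aR)-1,4,4,6-tetramethyl-1-[(triethylsilyl)oxy]-1,2,3,3a,4,5,8,8a-octahydroazulen-5-yl.

**Hydroazulene half**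

Step 1
Reactants: 1 2,4,4-trimethylcyclohex-2-en-1-one
Product: 2 2,4,4-trimethylcyclohexa-2,5-dien-1-one
Conditions: DDQ, TsOH (cat.), dioxane, reflux
Reagents that add atoms: none
Why: Quinone dehydrogenation of the enone through its dienol removes the C5/C6 hydrogens and cannot aromatise because C4 is quaternary.

Step 2
Reactants: 2 2,4,4-trimethylcyclohexa-2,5-dien-1-one; 3 2-(2-bromoethyl)-2-methyl-1,3-dioxolane
Product: 6 trimethyl({(3R)-4,4,6-trimethyl-3-[2-(2-methyl-1,3-dioxolan-2-yl)ethyl]cyclohexa-1,5-dien-1-yl}oxy)silane, via Grignard reagent 4 (not isolated), via magnesium dienolate 5 (not isolated)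
Conditions: Mg, THF, 25 °C; then 2, CuBr·SMe2 (5 mol %), (R)-1-[(S)-2-(diphenylphosphino)ferrocenyl]ethyldicyclohexylphosphine (6 mol %), t-BuOMe, −78 °C; then Me3SiCl, Et3N, −78 °C to rt
Reagents that add atoms: chlorotrimethylsilane C[Si](C)(C)Cl
Why: Copper-catalysed asymmetric conjugate addition of the Grignard reagent should occur at C5 of the unsubstituted enone arm (the α-methyl arm is deactivated), the chiral diphosphine–copper complex choosing the enone face to set the (R) centre, and the magnesium enolate is then O-silylated regiospecifically.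

Step 3
Reactants: 6 silyl dienol ether
Product: 7 trimethyl({(1S,5R,6R)-2,4,4-trimethyl-5-[2-(2-methyl-1,3-dioxolan-2-yl)ethyl]bicyclo[4.1.0]hept-2-en-1-yl}oxy)silane (cyclopropane anti to the side chain, expected major isomer)
Conditions: Et2Zn, CH2I2, CH2Cl2, 0 °C
Reagents that add atoms: diiodomethane ICI
Why: Simmons–Smith cyclopropanation (Furukawa variant) should attack the electron-rich silyl enol ether double bond of the 2-silyloxy diene in preference to the trisubstituted alkene; the two cyclopropane stereocentres are lost in the next step.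

Step 4
Reactants: 7 silyloxy vinylcyclopropane
Product: 10 (5R)-2,4,4-trimethyl-5-(3-oxobutyl)cyclohepta-2,6-dien-1-one, via chloro ketone 8 (not isolated), via ketal dienone 9 (not isolated)
Conditions: FeCl3, DMF, 0 °C to rt; NaOAc, MeOH, reflux; then 1 M HCl, THF, rt
Reagents that add atoms: water O
Why: Saegusa–Ito ring expansion: one-electron oxidation of the silyloxycyclopropane by FeCl3 cleaves the internal cyclopropane bond to the ring-enlarged β-chloro ketone, acetate eliminates HCl to the cross-conjugated cycloheptadienone, and dilute acid hydrolyses the dioxolane.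

Step 5
Reactants: 10 (5R)-2,4,4-trimethyl-5-(3-oxobutyl)cyclohepta-2,6-dien-1-one
Product: 11 (1R,3aR,8aR)-1-hydroxy-1,4,4,6-tetramethyl-2,3,3a,4,8,8a-hexahydroazulen-7(1H)-one (cis-fused, OH cis to the ring-fusion hydrogens)
Conditions: SmI2, HMPA, THF, −78 °C; aq. NH4Cl
Reagents that add atoms: none
Why: SmI2 ketyl–olefin (carbonyl–enone) reductive cyclisation in the 5-exo mode joins the ketone carbon to C6, the β-carbon of the unhindered enone; the three-atom tether enforces the cis ring fusion and the bulky samarium-bound oxygen takes the exo position anti to the enolate carbon, which places the hydroxyl trans to C8.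

Step 6
Reactants: 11 hydroxy enone
Product: 12 (1R,3aR,8aR)-1,4,4,6-tetramethyl-1-[(triethylsilyl)oxy]-2,3,3a,4,8,8a-hexahydroazulen-7(1H)-one
Conditions: Et3SiOTf, 2,6-lutidine, CH2Cl2, −78 °C
Reagents that add atoms: triethylsilyl trifluoromethanesulfonate CC[Si](CC)(CC)OS(=O)(=O)C(F)(F)F
Why: Silyl triflate silylation of the hindered tertiary alcohol is faster than enolisation of the enone at −78 °C and protects the alcohol for the acidic Claisen step and the Lewis-acid key step.

Step 7
Reactants: 12 silyl ether enone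
Product: 13 (1R,3aR,7S,8aR)-1,4,4,6-tetramethyl-1-[(triethylsilyl)oxy]-1,2,3,3a,4,7,8,8a-octahydroazulen-7-ol
Conditions: NaBH4, CeCl3·7H2O, MeOH, −78 °C
Reagents that add atoms: none
Why: Luche 1,2-reduction; hydride should arrive on the convex face of the cis-fused bicycle (the face of the ring-fusion hydrogens), so the C7–O bond lies on the concave face.

Step 8
Reactants: 13 allylic alcohol
Product: 14 ethyl 2-Az-acetate
Conditions: MeC(OEt)3, EtCO2H (cat.), 140 °C
Reagents that add atoms: triethyl orthoacetate CC(OCC)(OCC)OCC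
Why: Johnson–Claisen rearrangement: the ketene acetal on the C7 oxygen delivers the acetate carbon suprafacially to C5, so the C7 configuration is transferred to C5 (side chain on the concave face) and the double bond moves to C6=C7.

Step 9
Reactants: 14 ethyl 2-Az-acetate
Product: 15 2-Az-acetaldehyde
Conditions: i-Bu2AlH, CH2Cl2, −78 °C; aq. potassium sodium tartrate
Reagents that add atoms: none
Why: Partial ester reduction stops at the aldehyde because the tetrahedral aluminium hemiacetal is stable at low temperature.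

**Bis-epoxide half**

Step 10
Reactants: 16 dimethyl (2-oxopropyl)phosphonate; 17 geranyl bromide
Product: 18 dimethyl [(5E)-6,10-dimethyl-2-oxoundeca-5,9-dien-1-yl]phosphonate
Conditions: NaH, THF, 0 °C; n-BuLi, 0 °C; then 17, 0 °C to rt
Reagents that add atoms: none
Why: γ-Alkylation of the β-keto phosphonate dianion: the more basic terminal carbanion displaces the primary allylic bromide by SN2 with retention of the E geometry.

Step 11
Reactants: 18 dienyl keto phosphonate
Product: 19 dimethyl {4-[(2R,3R)-3-{2-[(2R)-3,3-dimethyloxiran-2-yl]ethyl}-3-methyloxiran-2-yl]-2-oxobutyl}phosphonate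
Conditions: 1,2:4,5-di-O-isopropylidene-β-D-erythro-2,3-hexodiulo-2,6-pyranose (0.6 equiv), KHSO5 (as 2KHSO5·KHSO4·K2SO4), K2CO3, Bu4NHSO4, Na2B4O7 buffer, MeCN–CH2(OMe)2–H2O, 0 °C
Reagents that add atoms: potassium peroxymonosulfate [K+].[O-]S(=O)(=O)OO
Why: Shi epoxidation: the chiral dioxirane epoxidises both trisubstituted alkenes through the spiro transition state, which with the D-fructose-derived ketone gives the (R)-configured epoxides, while the weakly acidic keto phosphonate is not enolised at pH 10.5.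

**Union and endgame**

Step 12
Reactants: 19 bis-epoxy keto phosphonate; 15 2-Az-acetaldehyde
Product: 20 (2E)-1-Az-6-[(2R,3R)-3-{2-[(2R)-3,3-dimethyloxiran-2-yl]ethyl}-3-methyloxiran-2-yl]hex-2-en-4-one
Conditions: NaH, THF, 0 °C; then 15, 0 °C to rt
Reagents that add atoms: none
Why: Horner–Wadsworth–Emmons olefination of the stabilised keto phosphonate anion joins the two halves as the E-enone; the epoxides are inert to this soft anion.

Step 13
Reactants: 20 E-enone
Product: 21 (3Z)-1-Az-6-[(2R,3R)-3-{2-[(2R)-3,3-dimethyloxiran-2-yl]ethyl}-3-methyloxiran-2-yl]-4-[(triethylsilyl)oxy]hex-3-ene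
Conditions: Et3SiH, RhCl(PPh3)3 (2 mol %), benzene, 50 °C
Reagents that add atoms: triethylsilane CC[SiH](CC)CC
Why: Rhodium-catalysed 1,4-hydrosilylation of the s-cis enone gives the regiodefined Z-silyl enol ether between C6 and C7, which enolisation of the saturated ketone could not deliver selectively.

Step 14
Reactants: 21 Z-silyl enol ether bis-epoxide
Product: 23 (3R,5aR,6R,9aR)-6-(2-Az-ethyl)-2,2,5a-trimethyl-3-[(trimethylsilyl)oxy]octahydro-1-benzoxepin-7(2H)-one, via epoxonium triflate 22 (not isolated)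
Conditions: Me3SiOTf, 2,6-di-tert-butyl-4-methylpyridine, CH2Cl2, −78 °C; aq. NaHCO3
Reagents that add atoms: trimethylsilyl trifluoromethanesulfonate C[Si](C)(C)OS(=O)(=O)C(F)(F)F
Why: Me3SiOTf silylates the terminal epoxide, the oxygen of the inner epoxide attacks its tertiary carbon C2 with inversion to give the bicyclic epoxonium ion 22, and the nucleophilic carbon C6 of the Z-silyl enol ether then opens 22 at the tertiary C5a with inversion, after which loss of Et3SiOTf unveils the C7 ketone. The closest known reaction type is the Lewis-acid-promoted tandem oxacyclisation–carbacyclisation of polyepoxides terminated by an enol silane. The oxepane closes first by a 7-endo epoxide opening, and the cyclohexane closes last in a 6-(enolendo)-exo-tet mode, which is a 6-endo opening of the epoxonium ion. C5a and C9a are relayed from the (2R,3R)-epoxide, whose E geometry and double anti opening translate into the trans fusion with an axial C5a methyl, and C3 keeps the configuration of the terminal epoxide. C6 is set by a chair transition state in which the Z-enol ether places the side chain equatorial, and it stays epimerisable next to the ketone toward this more stable arrangement. The step needs endo regioselectivity at both epoxides, secured by their tertiary cation-stabilising carbons, and tolerance of the trisubstituted alkene and the tertiary silyl ether, secured by aprotic conditions at −78 °C buffered with the hindered pyridine.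

Step 15
Reactants: 23 bicyclic ketone
Product: 24 (3R,5aR,6R,7S,9aR)-6-(2-Az-ethyl)-2,2,5a,7-tetramethyl-3-[(trimethylsilyl)oxy]decahydro-1-benzoxepin-7-ol
Conditions: MeMgBr, CeCl3, THF, −78 to 0 °C; aq. NH4Cl
Reagents that add atoms: methylmagnesium bromide C[Mg]Br
Why: Organocerium 1,2-addition suppresses enolisation of the hindered ketone; the axial face of C7 is blocked by the syn-axial C5a methyl, so methyl should add equatorially and the new hydroxyl is axial, cis to the C5a methyl (7S).

Step 16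
Reactants: 24 bis-silyl ether
Product: 25 (3R,5aR,6R,7S,9aR)-6-{2-[(1R,3aR,5S,8aR)-1-hydroxy-1,4,4,6-tetramethyl-1,2,3,3a,4,5,8,8a-octahydroazulen-5-yl]ethyl}-2,2,5a,7-tetramethyldecahydro-1-benzoxepine-3,7-diol
Conditions: Bu4NF, THF, 0 to 40 °C
Reagents that add atoms: none
Why: Fluoride cleaves both silyl ethers; no stereocentre is touched.

Step 17
Reactants: 25 triol
Product: 26 target
Conditions: Dess–Martin periodinane, NaHCO3, CH2Cl2, rt
Reagents that add atoms: none
Why: Dess–Martin oxidation converts the only secondary alcohol (C3) into the ketone; the two tertiary alcohols and the alkene are inert.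

**Compound list**

1 | 2,4,4-trimethylcyclohex-2-en-1-one | CC1=CC(C)(C)CCC1=O | starting material
2 | 2,4,4-trimethylcyclohexa-2,5-dien-1-one | CC1=CC(C)(C)C=CC1=O | intermediate
3 | 2-(2-bromoethyl)-2-methyl-1,3-dioxolane | CC1(CCBr)OCCO1 | starting material
4 | [2-(2-methyl-1,3-dioxolan-2-yl)ethyl]magnesium bromide | CC1(CC[Mg]Br)OCCO1 | intermediate
5 | bromomagnesium (3R)-4,4,6-trimethyl-3-[2-(2-methyl-1,3-dioxolan-2-yl)ethyl]cyclohexa-1,5-dien-1-olate | CC1=CC(C)(C)[C@H](CCC2(C)OCCO2)C=C1O[Mg]Br | intermediate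
6 | trimethyl({(3R)-4,4,6-trimethyl-3-[2-(2-methyl-1,3-dioxolan-2-yl)ethyl]cyclohexa-1,5-dien-1-yl}oxy)silane | CC1=CC(C)(C)[C@H](CCC2(C)OCCO2)C=C1O[Si](C)(C)C | intermediate
7 | trimethyl({(1S,5R,6R)-2,4,4-trimethyl-5-[2-(2-methyl-1,3-dioxolan-2-yl)ethyl]bicyclo[4.1.0]hept-2-en-1-yl}oxy)silane | CC1=CC(C)(C)[C@H](CCC3(C)OCCO3)[C@H]2C[C@@]12O[Si](C)(C)C | intermediate
8 | 6-chloro-2,4,4-trimethyl-5-[2-(2-methyl-1,3-dioxolan-2-yl)ethyl]cyclohept-2-en-1-one (C5 as in 9, C6 epimers) | CC1=CC(C)(C)[C@H](CCC2(C)OCCO2)C(Cl)CC1=O | intermediate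
9 | (5R)-2,4,4-trimethyl-5-[2-(2-methyl-1,3-dioxolan-2-yl)ethyl]cyclohepta-2,6-dien-1-one | CC1=CC(C)(C)[C@H](CCC2(C)OCCO2)C=CC1=O | intermediate
10 | (5R)-2,4,4-trimethyl-5-(3-oxobutyl)cyclohepta-2,6-dien-1-one | CC1=CC(C)(C)[C@H](CCC(C)=O)C=CC1=O | intermediate
11 | (1R,3aR,8aR)-1-hydroxy-1,4,4,6-tetramethyl-2,3,3a,4,8,8a-hexahydroazulen-7(1H)-one | CC1=CC(C)(C)[C@@H]2CC[C@@](C)(O)[C@@H]2CC1=O | intermediate
12 | (1R,3aR,8aR)-1,4,4,6-tetramethyl-1-[(triethylsilyl)oxy]-2,3,3a,4,8,8a-hexahydroazulen-7(1H)-one | CC1=CC(C)(C)[C@@H]2CC[C@@](C)(O[Si](CC)(CC)CC)[C@@H]2CC1=O | intermediate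
13 | (1R,3aR,7S,8aR)-1,4,4,6-tetramethyl-1-[(triethylsilyl)oxy]-1,2,3,3a,4,7,8,8a-octahydroazulen-7-ol | CC1=CC(C)(C)[C@@H]2CC[C@@](C)(O[Si](CC)(CC)CC)[C@@H]2C[C@@H]1O | intermediate
14 | ethyl 2-{(1R,3aR,5S,8aR)-1,4,4,6-tetramethyl-1-[(triethylsilyl)oxy]-1,2,3,3a,4,5,8,8a-octahydroazulen-5-yl}acetate | CC1=CC[C@@H]2[C@@H](CC[C@@]2(C)O[Si](CC)(CC)CC)C(C)(C)[C@H]1CC(=O)OCC | intermediate
15 | 2-{(1R,3aR,5S,8aR)-1,4,4,6-tetramethyl-1-[(triethylsilyl)oxy]-1,2,3,3a,4,5,8,8a-octahydroazulen-5-yl}acetaldehyde | CC1=CC[C@@H]2[C@@H](CC[C@@]2(C)O[Si](CC)(CC)CC)C(C)(C)[C@H]1CC=O | intermediate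
16 | dimethyl (2-oxopropyl)phosphonate | COP(=O)(OC)CC(C)=O | starting material
17 | geranyl bromide, (2E)-1-bromo-3,7-dimethylocta-2,6-diene | CC(C)=CCC/C(C)=C/CBr | starting material
18 | dimethyl [(5E)-6,10-dimethyl-2-oxoundeca-5,9-dien-1-yl]phosphonate | COP(=O)(OC)CC(=O)CC/C=C(\C)CCC=C(C)C | intermediate
19 | dimethyl {4-[(2R,3R)-3-{2-[(2R)-3,3-dimethyloxiran-2-yl]ethyl}-3-methyloxiran-2-yl]-2-oxobutyl}phosphonate | COP(=O)(OC)CC(=O)CC[C@H]1O[C@]1(C)CC[C@H]1OC1(C)C | intermediate
20 | (2E)-1-Az-6-[(2R,3R)-3-{2-[(2R)-3,3-dimethyloxiran-2-yl]ethyl}-3-methyloxiran-2-yl]hex-2-en-4-one | CC1=CC[C@@H]2[C@@H](CC[C@@]2(C)O[Si](CC)(CC)CC)C(C)(C)[C@H]1C/C=C/C(=O)CC[C@H]1O[C@]1(C)CC[C@H]1OC1(C)C | intermediate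
21 | (3Z)-1-Az-6-[(2R,3R)-3-{2-[(2R)-3,3-dimethyloxiran-2-yl]ethyl}-3-methyloxiran-2-yl]-4-[(triethylsilyl)oxy]hex-3-ene | CC1=CC[C@@H]2[C@@H](CC[C@@]2(C)O[Si](CC)(CC)CC)C(C)(C)[C@H]1CC/C=C(\O[Si](CC)(CC)CC)CC[C@H]1O[C@]1(C)CC[C@H]1OC1(C)C | intermediate
22 | bicyclic epoxonium triflate (oxonium oxygen bonded to C2, C5a and C9a; C3 silyl ether; enol ether intact) | CC1=CC[C@@H]2[C@@H](CC[C@@]2(C)O[Si](CC)(CC)CC)C(C)(C)[C@H]1CC/C=C(\O[Si](CC)(CC)CC)CC[C@H]1[O+]2C(C)(C)[C@H](O[Si](C)(C)C)CC[C@]12C.[O-]S(=O)(=O)C(F)(F)F | intermediate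
23 | (3R,5aR,6R,9aR)-6-(2-Az-ethyl)-2,2,5a-trimethyl-3-[(trimethylsilyl)oxy]octahydro-1-benzoxepin-7(2H)-one | CC1=CC[C@@H]2[C@@H](CC[C@@]2(C)O[Si](CC)(CC)CC)C(C)(C)[C@H]1CC[C@@H]1[C@@]2(C)CC[C@@H](O[Si](C)(C)C)C(C)(C)O[C@@H]2CCC1=O | intermediate
24 | (3R,5aR,6R,7S,9aR)-6-(2-Az-ethyl)-2,2,5a,7-tetramethyl-3-[(trimethylsilyl)oxy]decahydro-1-benzoxepin-7-ol | CC1=CC[C@@H]2[C@@H](CC[C@@]2(C)O[Si](CC)(CC)CC)C(C)(C)[C@H]1CC[C@@H]1[C@@]2(C)CC[C@@H](O[Si](C)(C)C)C(C)(C)O[C@@H]2CC[C@]1(C)O | intermediate
25 | (3R,5aR,6R,7S,9aR)-6-{2-[(1R,3aR,5S,8aR)-1-hydroxy-1,4,4,6-tetramethyl-1,2,3,3a,4,5,8,8a-octahydroazulen-5-yl]ethyl}-2,2,5a,7-tetramethyldecahydro-1-benzoxepine-3,7-diol | CC1=CC[C@@H]2[C@@H](CC[C@@]2(C)O)C(C)(C)[C@H]1CC[C@@H]1[C@@]2(C)CC[C@@H](O)C(C)(C)O[C@@H]2CC[C@]1(C)O | intermediate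
26 | (5aR,6R,7S,9aR)-7-hydroxy-6-{2-[(1R,3aR,5S,8aR)-1-hydroxy-1,4,4,6-tetramethyl-1,2,3,3a,4,5,8,8a-octahydroazulen-5-yl]ethyl}-2,2,5a,7-tetramethyloctahydro-1-benzoxepin-3(2H)-one | CC1=CC[C@@H]2[C@@H](CC[C@@]2(C)O)C(C)(C)[C@H]1CC[C@@H]1[C@@]2(C)CCC(=O)C(C)(C)O[C@@H]2CC[C@]1(C)O | target

Total step count: 17. Longest linear sequence: 15 steps (steps 1–9, then 12–17).

**Steps most likely to fail**

Step 14. The enol ether may open the inner epoxide before the oxepane has formed, or the epoxonium ion may lose a proton, so that the tandem closure is inefficient on the fully elaborated substrate. The fallback moves the same oxepane-then-cyclohexane closure to the small fragment and makes the union afterwards. It sets out from 19: Me3SiCl and Et3N convert the acidic keto phosphonate into the phosphonate-substituted silyl enol ether F1, whose position is fixed by the phosphonate. Me3SiOTf with 2,6-di-tert-butyl-4-methylpyridine at −78 °C then gives the bicyclic keto phosphonate F2 by the same epoxonium mechanism; since 15 is prepared beforehand, this remains the last ring closure of the synthesis. Horner–Wadsworth–Emmons reaction of F2 with 15 (NaH, THF) gives the alkylidene ketone F3. Conjugate reduction with [(Ph3P)CuH]6 and an equilibrating work-up should place the side chain equatorial and returns to the route at 23.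

Step 5. SmI2 may reduce or dimerise the cross-conjugated dienone faster than the carbon–carbon bond forms, or facial control at the new carbinol carbon may be poor. The fallback replaces the ketyl by a neutral α-silyloxy radical generated by hydrogen-atom transfer. It sets out from 10: LiN(SiMe3)2 and Et3SiCl at −78 °C give the kinetic terminal silyl enol ether F4 (the dienone has no α-hydrogen). Fe(acac)3 and PhSiH3 in EtOH then transfer a hydrogen atom to the enol ether terminus, and the tertiary α-silyloxy radical should add 5-exo to the enone with the bulky silyloxy group exo. This gives the silyl ether directly and returns at 12, so step 6 is not needed.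

Step 2. Facial discrimination by the copper catalyst may be insufficient with this functionalised Grignard reagent, or 1,2-addition may compete. The fallback gives up asymmetric catalysis for a separation of enantiomers. It sets out from 2: ligand-free CuBr·SMe2-catalysed addition of 4 with an NH4Cl quench gives the racemic enone F5. Preparative chromatography on a chiral stationary phase separates the (R)-enone F6. LiN(i-Pr)2 and Me3SiCl at −78 °C form the kinetic cross-conjugated silyl dienol ether, which returns to the route at 6.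

Further compounds
F1 | step 14 | dimethyl [(1Z)-4-[(2R,3R)-3-{2-[(2R)-3,3-dimethyloxiran-2-yl]ethyl}-3-methyloxiran-2-yl]-2-[(trimethylsilyl)oxy]but-1-en-1-yl]phosphonate | COP(=O)(OC)/C=C(\O[Si](C)(C)C)CC[C@H]1O[C@]1(C)CC[C@H]1OC1(C)C
F2 | step 14 | dimethyl {2,2,5a-trimethyl-7-oxo-3-[(trimethylsilyl)oxy]decahydro-1-benzoxepin-6-yl}phosphonate (C3, C5a and C9a arranged as in 23; C6 epimers) | COP(=O)(OC)C1C(=O)CC[C@H]2OC(C)(C)[C@H](O[Si](C)(C)C)CC[C@]12C
F3 | step 14 | 6-(2-Az-ethylidene) analogue of 23 (either alkene geometry) | CC1=CC[C@@H]2[C@@H](CC[C@@]2(C)O[Si](CC)(CC)CC)C(C)(C)[C@H]1CC=C1C(=O)CC[C@H]2OC(C)(C)[C@H](O[Si](C)(C)C)CC[C@]12C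
F4 | step 5 | (5R)-2,4,4-trimethyl-5-{3-[(triethylsilyl)oxy]but-3-en-1-yl}cyclohepta-2,6-dien-1-one | CC1=CC(C)(C)[C@H](CCC(=C)O[Si](CC)(CC)CC)C=CC1=O
F5 | step 2 | racemic 2,4,4-trimethyl-5-[2-(2-methyl-1,3-dioxolan-2-yl)ethyl]cyclohex-2-en-1-one | CC1=CC(C)(C)C(CCC2(C)OCCO2)CC1=O
F6 | step 2 | (5R)-2,4,4-trimethyl-5-[2-(2-methyl-1,3-dioxolan-2-yl)ethyl]cyclohex-2-en-1-one | CC1=CC(C)(C)[C@H](CCC2(C)OCCO2)CC1=O
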